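The cyclohexene ring is disconnected across C2–C3 and C1–C6, because O3 and O6 sit cis on the two allylic carbons that flank the C1=C2 double bond carrying C7. A copper bis(oxazoline)-catalysed Diels–Alder reaction between (E,E)-1,4-diacetoxybutadiene and the chelating imide 3-propioloyl-oxazolidin-2-one makes the ring, both bonds, all seven skeletal carbons and the C3/C6 stereocentres in one operation. Osmylation of the remaining C4=C5 double bond anti to the acetates then sets C4 and C5. A cyclic orthobenzoate protects that diol and later becomes the O5 benzoate, while one hydride step unmasks O3, O6 and C7–OH.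

Key step: step 2

Numbering: ring carbons are numbered as in the target (C1 bears C7, C2 is the alkene CH, C3–C6 bear O3–O6).

Assumption: the sense of induction is taken from the square-planar chelate model (the ligand tert-butyl nearest the acyl group screens one alkyne face, and the C4=C5 edge of the diene lies on the acyl-oxygen side, away from the oxazolidinone CH2), which points to the (S,S)-ligand for the (3S,6R) adduct; because this is untested for an alkyne, the mirror-image ligand is to be used instead should a trial run favour the (3R,6S) adduct.

**Step 1**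
Reactants: 1 propiolic acid; 2 oxazolidin-2-one
Product: 5 3-(prop-2-ynoyl)-1,3-oxazolidin-2-one, via propiolic pivalic anhydride 3 (not isolated), via lithiated oxazolidin-2-one 4 (not isolated)
Conditions: 1, PivCl, Et3N, THF, −78 to 0 °C (gives 3); 2, n-BuLi, THF, −78 °C (gives 4); 3 added to 4, −78 to −20 °C; aq. NH4Cl
Reagents that add atoms: none
Why: N-acylation of a lithiated oxazolidinone by a mixed pivalic anhydride, in which the nitrogen anion attacks the unhindered propioloyl carbonyl and not the tert-butyl-shielded one, while the low temperature holds back conjugate addition to the ynoyl group; no stereocentre is formed.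

**Step 2**
Reactants: 5 3-(prop-2-ynoyl)-1,3-oxazolidin-2-one; 6 (1E,3E)-buta-1,3-diene-1,4-diyl diacetate
Product: 7 (3S,6R)-3,6-diacetoxy-1-[(2-oxo-1,3-oxazolidin-3-yl)carbonyl]cyclohexa-1,4-diene (acetoxy groups cis)
Conditions: [Cu((S,S)-t-Bu-box)](SbF6)2 (10 mol %, from CuCl2, AgSbF6 and 2,2'-(propane-2,2-diyl)bis[(4S)-4-tert-butyl-4,5-dihydro-1,3-oxazole], AgCl filtered off), 6 (2 equiv), CH2Cl2, −40 to −20 °C; cold filtration through neutral Al2O3, solution used at once
Reagents that add atoms: none
Why: The two imide carbonyls of 5 chelate the cationic divalent copper centre, which lowers the LUMO of the conjugated alkyne π bond so that the s-cis diene adds suprafacially in a concerted, asynchronous, normal-electron-demand [4+2] cycloaddition that forms C2–C3 and C1–C6 together. The closest known reaction types are the copper bis(oxazoline)-catalysed enantioselective Diels–Alder reactions of N-acryloyl oxazolidinones with 1-acetoxybutadiene and the chiral copper Lewis acid-catalysed Diels–Alder reactions of two-point-binding propiolamides with dienes. The six-membered carbocycle is closed by this intermolecular 4π + 2π cycloaddition itself, both ring bonds being made in the one step. C3 and C6 come from the diene termini: their cis relationship follows from the E,E geometry and suprafacial addition, and their absolute configuration from the ligand tert-butyl group that screens one face of the bound alkyne together with the preferred placement of the C4=C5 edge of the diene on the acyl-oxygen side. Only enantioselection is needed, since the symmetric diene raises no regiochemical question and an alkyne gives no endo/exo pair; the two-point binding of the imide is what lets the catalyst tell the two approaches apart.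

**Step 3**
Reactants: 7 (3S,6R)-3,6-diacetoxy-1-[(2-oxo-1,3-oxazolidin-3-yl)carbonyl]cyclohexa-1,4-diene
Product: 8 3,6-di-O-acetyl-4,5-diol (O4 and O5 cis to each other and on the ring face opposite O3 and O6; C1 still the oxazolidinone imide)
Conditions: K2OsO2(OH)4 (1 mol %), NMO (1.2 equiv), citric acid (1 equiv), t-BuOH/H2O (1:1), 0 to 10 °C; aq. Na2SO3
Reagents that add atoms: N-methylmorpholine N-oxide, C[N+]1([O-])CCOCC1; water, O
Why: Catalytic osmium syn-dihydroxylation with NMO as terminal oxidant, in which the isolated cis-disubstituted C4=C5 reacts in preference to the acyl-conjugated trisubstituted C1=C2, the osmium reagent adds to the face opposite the two acetoxy groups (as is usual for cis-3,6-diacyloxycyclohexenes) and so places O4 and O5 trans to O3 and O6, and the citric acid buffer keeps out base that could eliminate acetic acid.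

**Step 4**
Reactants: 8 3,6-di-O-acetyl-4,5-diol; 9 trimethyl orthobenzoate
Product: 10 4,5-O-(methoxy)(phenyl)methylidene derivative of 8 (cyclic methyl orthobenzoate, cis-fused 2-methoxy-2-phenyl-1,3-dioxolane, both epimers at the orthoester carbon)
Conditions: 9 (3 equiv), CSA (5 mol %), CH2Cl2, rt; Et3N quench
Reagents that add atoms: trimethyl orthobenzoate (9), COC(OC)(OC)c1ccccc1
Why: Acid-catalysed orthoester exchange, in which the only free diol, the cis-4,5 pair, displaces two methoxy groups of 9 to close the five-membered dioxolane without touching any ring stereocentre (the two orthoester epimers converge in step 7).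

**Step 5**
Reactants: 10 cyclic orthobenzoate imide diacetate
Product: 11 triol with free O3–H, O6–H and C7–OH and the 4,5-orthobenzoate intact
Conditions: LiBH4 (excess), MeOH (2 equiv), THF, 0 °C to rt; aq. NaOH and potassium sodium tartrate work-up (kept basic)
Reagents that add atoms: none
Why: Reductive cleavage of an N-acyl oxazolidinone with LiBH4, in which the activated imide carbonyl is reduced in the 1,2-sense to the allylic alcohol with release of oxazolidin-2-one, the excess hydride reduces both acetates to ethanol, and the orthoester, inert to base and hydride, survives the basic work-up.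

**Step 6**
Reactants: 11 triol orthobenzoate; 12 benzoyl chloride
Product: 13 O7-monobenzoate of 11 (O3–H and O6–H free, 4,5-orthobenzoate intact)
Conditions: BzCl (1.05 equiv), pyridine/CH2Cl2, −40 to −20 °C; aq. NaHCO3
Reagents that add atoms: benzoyl chloride (12), O=C(Cl)c1ccccc1
Why: Kinetically selective O-acylation, in which one equivalent of acid chloride at low temperature esterifies the unhindered primary allylic hydroxyl well before the two flanked secondary ones, and the excess pyridine keeps the orthoester away from acid.

**Step 7**
Reactants: 13 O7-benzoate 4,5-orthobenzoate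
Product: 14 [(3R,4S,5R,6S)-5-(benzoyloxy)-3,4,6-trihydroxycyclohex-1-en-1-yl]methyl benzoate (target)
Conditions: AcOH/H2O (4:1), 0 °C to rt; toluene azeotrope below 30 °C
Reagents that add atoms: water, O
Why: Acid hydrolysis of a cyclic orthoester through the 2-phenyl-1,3-dioxolan-2-ylium ion and its hemiorthoester, which opens under stereoelectronic control to the axial ester and the equatorial alcohol; in the favoured half-chair O6 is pseudoaxial (avoiding A(1,2) strain with the C1 substituent), so O5 is axial and keeps the benzoate while O4 is freed, and no stereocentre is altered.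

**Compound list**
1 | propiolic acid (prop-2-ynoic acid) | C#CC(=O)O | starting material
2 | oxazolidin-2-one | O=C1NCCO1 | starting material
3 | 2,2-dimethylpropanoic prop-2-ynoic anhydride (propiolic pivalic anhydride) | C#CC(=O)OC(=O)C(C)(C)C | intermediate
4 | lithium 2-oxo-1,3-oxazolidin-3-ide (lithiated oxazolidin-2-one) | [Li+].O=C1[N-]CCO1 | intermediate
5 | 3-(prop-2-ynoyl)-1,3-oxazolidin-2-one | C#CC(=O)N1CCOC1=O | intermediate
6 | (1E,3E)-buta-1,3-diene-1,4-diyl diacetate | CC(=O)O/C=C/C=C/OC(C)=O | starting material
7 | (3S,6R)-3,6-diacetoxy-1-[(2-oxo-1,3-oxazolidin-3-yl)carbonyl]cyclohexa-1,4-diene, acetoxy groups cis | O=C(N1CCOC1=O)C1=C[C@@H](OC(C)=O)C=C[C@H]1OC(C)=O | intermediate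
8 | 3,6-di-O-acetyl-4,5-dihydroxy-1-[(2-oxo-1,3-oxazolidin-3-yl)carbonyl]cyclohex-1-ene, O4/O5 cis and trans to O3/O6 | O=C(N1CCOC1=O)C1=C[C@@H](OC(C)=O)[C@H](O)[C@H](O)[C@H]1OC(C)=O | intermediate
9 | trimethyl orthobenzoate | COC(OC)(OC)c1ccccc1 | starting material
10 | 4,5-O-[(methoxy)(phenyl)methylidene] derivative of 8 (cyclic orthobenzoate, ring configuration as in 8, epimers at the orthoester carbon) | O=C(N1CCOC1=O)C1=C[C@@H](OC(C)=O)[C@@H]2OC(OC)(c3ccccc3)O[C@@H]2[C@H]1OC(C)=O | intermediate
11 | 1-(hydroxymethyl)cyclohex-1-ene-3,6-diol 4,5-O-[(methoxy)(phenyl)methylidene] orthoester (C3–C6 configured as in 14) | OCC1=C[C@@H](O)[C@@H]2OC(OC)(c3ccccc3)O[C@@H]2[C@H]1O | intermediate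
12 | benzoyl chloride | O=C(Cl)c1ccccc1 | starting material
13 | O7-benzoate of 11 | O=C(OCC1=C[C@@H](O)[C@@H]2OC(OC)(c3ccccc3)O[C@@H]2[C@H]1O)c1ccccc1 | intermediate
14 | [(3R,4S,5R,6S)-5-(benzoyloxy)-3,4,6-trihydroxycyclohex-1-en-1-yl]methyl benzoate | O=C(OCC1=C[C@@H](O)[C@H](O)[C@H](OC(=O)c2ccccc2)[C@H]1O)c1ccccc1 | target

**Totals**
Total step count: 7. Longest linear sequence: 7 steps (1 to 14 through steps 1–7).

**Steps most likely to fail**

Step 2. The acyloxy diene may add too slowly to the copper-bound ynoyl imide, the Lewis acid may provoke loss of acetic acid from the adduct (aromatisation), or the two placements of the diene over the alkyne may be poorly told apart, so that enantioselectivity erodes. The fallback replaces catalyst control by a covalent auxiliary and pressure activation. It sets out from anhydride 3 (made from 1 as in step 1) and diene 6. Anhydride 3 acylates lithium (4S)-4-benzyl-2-oxo-1,3-oxazolidin-3-ide F1 (from commercial (S)-4-benzyloxazolidin-2-one and n-BuLi) to give (S)-4-benzyl-3-(prop-2-ynoyl)-1,3-oxazolidin-2-one F2. F2 and 6 are then combined without any Lewis acid under about 12 kbar in CH2Cl2 at room temperature, where no acid is present to eliminate acetic acid. The two adducts are now diastereomers, and the (3S,6R)-configured adduct F3 is separated by chromatography or crystallisation, if need be only after dihydroxylation as in step 3 (diol F4) and orthoester formation as in step 4 (orthobenzoate F5). LiBH4 as in step 5 then releases the auxiliary, and the fallback comes back to the route at 11.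

Step 7. The hemiorthoester may open through the other half-chair and leave the benzoate on O4, or the ester may wander between the cis oxygens O5 and O4 during isolation. The fallback sets out from 13 and uses the opposite regiochemical rule. The orthoester is removed entirely by acid-catalysed exchange with methanol (PPTS, MeOH, rt) to give [(3R,4S,5R,6S)-3,4,5,6-tetrahydroxycyclohex-1-en-1-yl]methyl benzoate F6. Its cis-4,5-diol is then monobenzoylated under diarylborinic acid catalysis (2-aminoethyl diphenylborinate, BzCl, i-Pr2NEt, MeCN), which acylates the equatorial oxygen of a cis-diol. This delivers the O5 ester in exactly the case where the axial-selective opening of step 7 does not, and the fallback comes back to the route at 14.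

Step 6. Acylation may spill over to the secondary allylic hydroxyls O3 and O6, or adventitious acid may open the orthoester during the reaction. The fallback sets out from 10 and differentiates the hydroxyls by the order in which they are unveiled. NaBH4 in THF/H2O at 0 °C reduces only the imide and gives the 3,6-di-O-acetyl primary alcohol F7. BzCl in pyridine esterifies its single free hydroxyl to give O7-benzoate F8. Aqueous AcOH opens the orthoester as in step 7 to the 5,7-di-O-benzoyl-3,6-di-O-acetyl compound F9. Acid-catalysed methanolysis (HCl from AcCl in MeOH, 0 °C to rt), which removes acetates much faster than benzoates, then frees O3 and O6, and the fallback comes back to the route at 14.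

**Further compounds**
F1 | step 2 | lithium (4S)-4-benzyl-2-oxo-1,3-oxazolidin-3-ide | [Li+].O=C1[N-][C@@H](Cc2ccccc2)CO1
F2 | step 2 | (S)-4-benzyl-3-(prop-2-ynoyl)-1,3-oxazolidin-2-one | C#CC(=O)N1[C@@H](Cc2ccccc2)COC1=O
F3 | step 2 | (3S,6R)-3,6-diacetoxy-1-{[(4S)-4-benzyl-2-oxo-1,3-oxazolidin-3-yl]carbonyl}cyclohexa-1,4-diene | O=C(N1[C@@H](Cc2ccccc2)COC1=O)C1=C[C@@H](OC(C)=O)C=C[C@H]1OC(C)=O
F4 | step 2 | 4,5-diol of F3 (O4/O5 cis, trans to O3/O6) | O=C(N1[C@@H](Cc2ccccc2)COC1=O)C1=C[C@@H](OC(C)=O)[C@H](O)[C@H](O)[C@H]1OC(C)=O
F5 | step 2 | 4,5-O-[(methoxy)(phenyl)methylidene] orthoester of F4 | O=C(N1[C@@H](Cc2ccccc2)COC1=O)C1=C[C@@H](OC(C)=O)[C@@H]2OC(OC)(c3ccccc3)O[C@@H]2[C@H]1OC(C)=O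
F6 | step 7 | [(3R,4S,5R,6S)-3,4,5,6-tetrahydroxycyclohex-1-en-1-yl]methyl benzoate | O=C(OCC1=C[C@@H](O)[C@H](O)[C@H](O)[C@H]1O)c1ccccc1
F7 | step 6 | 3,6-di-O-acetyl-1-(hydroxymethyl)cyclohex-1-ene 4,5-O-[(methoxy)(phenyl)methylidene] orthoester | OCC1=C[C@@H](OC(C)=O)[C@@H]2OC(OC)(c3ccccc3)O[C@@H]2[C@H]1OC(C)=O
F8 | step 6 | O7-benzoate of F7 | O=C(OCC1=C[C@@H](OC(C)=O)[C@@H]2OC(OC)(c3ccccc3)O[C@@H]2[C@H]1OC(C)=O)c1ccccc1
F9 | step 6 | 3,6-di-O-acetyl-5,7-di-O-benzoyl compound with free O4–H | O=C(OCC1=C[C@@H](OC(C)=O)[C@H](O)[C@H](OC(=O)c2ccccc2)[C@H]1OC(C)=O)c1ccccc1
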